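## The problem

Compound 28 is honokiol whose 2-hydroxyl is etherified with C4 of cryptomeridiol (eudesmane-4α,11-diol). The terpene half is a trans-fused decalin (ring A: C1–C5 and C10; ring B: C5–C10) with four stereocentres, 4R, 5R, 7R and 10R. C4 (oxygen-bearing) and C10 (all-carbon) are quaternary, and their methyl groups are 1,3-diaxial. At C4 the oxygen is equatorial and the methyl axial, which is the less stable arrangement. Methyl addition to a 4-ketone or a reversible aldol would therefore give the wrong epimer, and C4 has to come from a stereospecific event. C7 is remote from the ring fusion and can steer only through ring conformation. C4 and C5 are vicinal and can be encoded together in the geometry of a 4,5-alkene, and C10 is fixed relative to C5 when the ring-fusion bond is made. The ether is a tertiary alkyl aryl ether next to an ortho aryl group: it is hard to make and ionises under acid once made. The two allyl groups rule out hydrogenation, peracids and isomerising conditions late in the route, and the C11 tertiary carbinol must be told apart from the C4 one. The enabling feature is that the ring-fusion bond C5–C10 lies between the oxygenated carbon C4 and C9. With a carbonyl at C9 and an epoxide across C4–C5 in the ten-membered ring C1–C10, C10 is nucleophilic and C5 electrophilic, so one bond across that ring makes ring A, ring B, the C5 and C10 stereocentres and the free C4 alkoxide.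

## Retrosynthesis

**Silyl ether and ring-A allyl group.** 28 is traced to its C11 triethylsilyl ether 27, and the allyl group para to the ether oxygen is cut at its aryl–CH2 bond to give chloride 26. The allyl group is put on last because the oxidant needed to make the arylating reagent would epoxidise it; a chloride stays silent until then. The forward steps must allylate an electron-rich aryl chloride without moving the double bonds, and must remove silicon without acid.

**Biaryl bond.** 26 is cut between the two arenes into bromide 21 and boronate 25. Arylating with the preassembled biaryl was rejected because its iodonium salt would have to be made by oxidation in the presence of an allyl group and a phenol. 25 goes back through 24 and 23 to 22; the Claisen rearrangement places the allyl group ortho to the hydroxyl. The coupling must choose C–Br over C–Cl.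

**Aryl ether.** 21 is cut at the O–C(aryl) bond, not at C4–O, into the tertiary alcohol 16 and the iodonium salt 19 (from 17). Cutting at C4–O would mean a tertiary cation, loss of the C4 configuration and elimination. The forward reaction asks a shielded tertiary alkoxide to accept the correct aryl ligand, and the C11 hydroxyl must be masked, hence the silyl ether carried from the start.

**C9 carbonyl.** A carbonyl is added back at C9 (16 ⇐ 14). It costs one deoxygenation but makes C10 acidic.

**Ring-fusion bond C5–C10.** 14 is cut between C5 and C10 with the C4 oxygen tied back to C5 as an epoxide, giving the ten-membered epoxy ketone 12. Against the neighbouring cuts (C4–C5 by aldol, C10–C1 by Michael addition) this one sets C4 and C5 together and stereospecifically, and removes both rings and two stereocentres at once. The forward reaction needs the more substituted enolate, attack at C5 and not at C4, and the trans-decalin chair–chair geometry.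

**Epoxide.** 12 is traced to the E-alkene 11. The alkene geometry fixes C4 relative to C5; only the face relative to C7 remains to be chosen.

**Ten-membered ring.** 11 is the oxy-Cope product of the 1,2-dialkenylcyclohexanol 8: reconnecting C4–C9 and cutting C6–C7 shrinks the ring to a cyclohexane. C7 then maps onto the quaternary methyl/vinyl carbon of 8, so one stereocentre set early controls C7 by chair-transition-state chirality transfer.

**Cyclohexanol.** 8 is cut at the carbinol–alkenyl bond into ketone 6 and alkenyl iodide 4. 6 comes from 5 by enantioselective α-vinylation, and 4 from 1 through silyl ether 2.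

## Roads not taken

**Alternative 1:** Ring A is taken apart at C3–C4 (aldol) and at C10–C1 plus C5–C4 (photocycloaddition), leading back to (R)-α-terpineol A2 and pentane-2,4-dione A3. In the key step, irradiation of enolised A3 with A2 would give a cyclobutanol that opens by retro-aldol to the 1,5-diketone A1. An aldol would then close ring A to the 4-hydroxy-2-ketone A4, and the extra carbonyl would be removed.
- Merits: C7 comes from the chiral pool, two ring-A bonds form in one operation from commodity chemicals, and the decalin would be reached in fewer steps than the eight that lead to 16. On step count and cost this road is better.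
- Weak points: the acetyl and oxopropyl groups of A1 are cis, so C5 must be epimerised. The face of the cyclohexene is chosen only by a 1,4-remote substituent. The aldol between two methyl ketones can run in two directions and is reversible, so C4 would settle with the methyl equatorial and the hydroxyl axial, the epimer of A4. The two tertiary hydroxyls still have to be differentiated.
- Comparison: the chosen plan is longer, but it derives C4 and C5 from alkene geometry and an inversion, fixes C7 by chirality transfer, and has no regiochemical choice in ring closure. Both need one carbonyl removal.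

**Alternative 2:** No eudesmane bond is cut; two C–C bonds of the ether-bearing arene are. The alkynyl ether A6 of the C4 oxygen, already carrying the second aryl ring, would add across C3 and C6 of methyl coumalate A7 and lose carbon dioxide to give benzoate A5.
- Merits: no hindered alkoxide has to be arylated, the biaryl bond is carried in, and regiochemistry follows from the polarisation of the two partners. In convergence on the arene side this road is better than steps 9, 10, 14 and 15.
- Weak points: A6 is an alkynyl ether of a tertiary alcohol with β-hydrogens at C3, C5 and C15. Such ethers fragment by a retro-ene path to a ketene and an alkene at temperatures below those a pyrone cycloaddition needs. The ester of A5 is one carbon short of the allyl group and needs about three more steps. The decalin problem is untouched, so 16 is still required.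
- Comparison: the chosen plan keeps the C4–O bond out of danger and arylates with a stable reagent near room temperature, at the price of two palladium couplings.

**Alternative 3:** Ring A is cut at C2–C3, back to the triethylsilyl ether of natural elemol A9, in which C5, C7 and C10 are already correct. Divalent palladium would activate the vinyl group, the isopropenyl methylene would attack its terminus, water would trap the C4 cation and β-hydride elimination would give A8. Hydrogenation of the C1–C2 alkene would then give 16.
- Merits: about three steps to 16 instead of eight, three stereocentres from the chiral pool and no carbonyl to remove. In step economy and absolute stereocontrol this road is clearly better, and should be preferred if its key step worked.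
- Weak points: this oxidative cyclisation with water capture has no close precedent. Divalent palladium normally catalyses the Cope rearrangement of 1,5-dienes, which would open the six-membered ring, and a terminal vinyl group under wet, quinone-reoxidised conditions is a Wacker substrate. C4 would be set by capture of a cation, with elimination competing. The supply of natural elemol of defined purity is uncertain.
- Comparison: the chosen plan sets every stereocentre by a reaction type that is known on its bond class, and sets C4 stereospecifically.

Key step: step 7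

## Route

Remark: eudesmane numbering (C1–C15) is used for the decalins and for the ten-membered ring. Commercial 5 is a cis/trans mixture, and the methyl-bearing CH next to the carbonyl (later C10) is carried as both epimers until step 7, where it becomes the enolate carbon.

Remark: which antipode of the ligand in step 3 gives the 2S ketone has to be established in the first runs; both antipodes can be made.

Step 1
Reactants: 1 2-methylbut-3-yn-2-ol
Product: 2 triethyl[(2-methylbut-3-yn-2-yl)oxy]silane
Conditions: TESCl, imidazole, DMF, 0 → 23 °C
Reagents that add atoms: chlorotriethylsilane, CC[Si](Cl)(CC)CC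
Why: Silyl ether formation at a tertiary propargylic alcohol, whose linear alkyne arm leaves the hydroxyl accessible; the triethylsilyl group withstands organolithium, hydride and alkoxide bases and is removed by fluoride at the end.

Step 2
Reactants: 2 triethyl[(2-methylbut-3-yn-2-yl)oxy]silane
Product: 4 triethyl{[(3E)-4-iodo-2-methylbut-3-en-2-yl]oxy}silane, via alkenylzirconocene chloride 3 (not isolated)
Conditions: Cp2Zr(H)Cl, THF, 23 °C; then I2, 0 °C
Reagents that add atoms: iodine, II
Why: Hydrozirconation of a terminal alkyne is a syn addition that places zirconium on the terminal carbon, and iodinolysis of the C–Zr bond proceeds with retention, so only the E iodide is expected.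

Step 3
Reactants: 5 2,6-dimethylcyclohexan-1-one
Product: 6 (2S)-2-ethenyl-2,6-dimethylcyclohexan-1-one (both C6 epimers)
Conditions: vinyl bromide, Pd2(dba)3 (cat.), 2-(dicyclohexylphosphino)-2'-(dimethylamino)-1,1'-binaphthyl (one antipode, cat.), NaOtBu, toluene, 23 °C; 5 in excess
Reagents that add atoms: bromoethene, C=CBr
Why: Palladium-catalysed asymmetric α-vinylation of a ketone enolate, a reaction known to build α-methyl-α-vinyl quaternary carbons on cyclic ketones; the chiral monophosphine differentiates the enolate faces in the C–C reductive elimination that creates C2, and the product cannot racemise because C2 carries no hydrogen. The excess of 5 is meant to hold back a second vinylation at C6.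

Step 4
Reactants: 4 triethyl{[(3E)-4-iodo-2-methylbut-3-en-2-yl]oxy}silane; 6 (2S)-2-ethenyl-2,6-dimethylcyclohexan-1-one
Product: 8 (2S)-2-ethenyl-2,6-dimethyl-1-[(1E)-3-methyl-3-(triethylsilyloxy)but-1-en-1-yl]cyclohexan-1-ol (mixture at C1 and C6), via alkenyllithium 7 (not isolated)
Conditions: 4, t-BuLi (2 equiv), Et2O, −78 °C; then 6, −78 → −20 °C; H2O
Reagents that add atoms: none
Why: Iodine–lithium exchange with retention of alkene geometry, then 1,2-addition of the alkenyllithium to the hindered ketone, as in additions to 2,2,6-trialkylcyclohexanones. The configuration created at C1 is not controlled and need not be, because each C1/C6 isomer has a chair oxy-Cope transition state that leads to the same product in step 5.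

Step 5
Reactants: 8 (2S)-2-ethenyl-2,6-dimethyl-1-[(1E)-3-methyl-3-(triethylsilyloxy)but-1-en-1-yl]cyclohexan-1-ol
Product: 11 (6E,9S)-2,6-dimethyl-9-[2-(triethylsilyloxy)propan-2-yl]cyclodec-6-en-1-one (both C2 epimers), via potassium alkoxide 9 (not isolated), via potassium enolate 10 (not isolated)
Conditions: KH, 18-crown-6, THF, 0 → 40 °C; then aq. NH4Cl
Reagents that add atoms: none
Why: Anionic oxy-Cope rearrangement ([3,3] shift accelerated by the alkoxide), the established ring expansion of 1,2-dialkenylcyclohexanols to cyclodec-5-enones. In the chair transition state the ring methylene on the quaternary carbon is pseudo-equatorial, which gives the E trisubstituted alkene, and the silyloxyalkyl group on the E alkenyl terminus is pseudo-equatorial, so the 2S quaternary centre is translated into the 9S centre (C7 of the eudesmane) while C1 and C2 of 8 lose their stereochemistry.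

Step 6
Reactants: 11 (6E,9S)-2,6-dimethyl-9-[2-(triethylsilyloxy)propan-2-yl]cyclodec-6-en-1-one
Product: 12 (6R,7R,9S)-6,7-epoxy-2,6-dimethyl-9-[2-(triethylsilyloxy)propan-2-yl]cyclodecan-1-one (trans epoxide; both C2 epimers)
Conditions: 1,2:4,5-di-O-isopropylidene-β-D-erythro-2,3-hexodiulo-2,6-pyranose (D-fructose-derived Shi ketone, 30 mol %), KHSO5 (as 2KHSO5·KHSO4·K2SO4), K2CO3, Bu4NHSO4 (cat.), MeCN–CH2(OMe)2–aq. Na2B4O7 buffer (pH 10.5), 0 °C
Reagents that add atoms: potassium peroxymonosulfate, [K+].[O-]S(=O)(=O)OO
Why: Shi asymmetric epoxidation (chiral dioxirane) of a trisubstituted E alkene, stereospecific in alkene geometry so that the trans epoxide results. The D-fructose-derived ketone delivers oxygen to the face that gives the R,R epoxide; this is also the outer face of the ring conformer inherited from the oxy-Cope chair (C9 substituent pseudo-equatorial, ring methyl anti to the C9 hydrogen), the face that peracids attack in E-4,5-germacrenes, so catalyst and substrate should reinforce each other.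

Step 7
Reactants: 12 (6R,7R,9S)-6,7-epoxy-2,6-dimethyl-9-[2-(triethylsilyloxy)propan-2-yl]cyclodecan-1-one
Product: 14 (4R,5R,7S,10S)-4-hydroxy-11-(triethylsilyloxy)eudesman-9-one [(3S,4aR,5R,8aS)-5-hydroxy-5,8a-dimethyl-3-[2-(triethylsilyloxy)propan-2-yl]octahydronaphthalen-1(2H)-one; 4α-OH 5α-H 10β-CH3], via potassium enolate 13 (not isolated)
Conditions: KOtBu, t-BuOH–THF, 23 → 60 °C; then aq. NH4Cl
Reagents that add atoms: none
Why: tert-Butoxide in tert-butanol equilibrates the ketone with its enolates, and the tetrasubstituted C9=C10 enolate 13 attacks the secondary epoxide carbon C5 from the side opposite the C5–O bond, which forms C5–C10 and releases the C4 alkoxide; the closest known reaction type is the intramolecular alkylation of a ketone enolate by an epoxide, run here across a ring as in base-induced cyclisations of epoxygermacranones. Ring B (C5–C10) closes in the 6-(enolendo)-exo-tet mode and ring A (C1–C5 and C10) as a 6-(enolexo) closure that is endo with respect to the epoxide, both through the one transannular bond. C5 is set by inversion and C4 is not touched, so the trans epoxide becomes the 4α-oxygen/5α-hydrogen pair without any equilibration. C10 is set by the enolate face: a chair ring A, fixed by the epoxide geometry, leaves two chair–chair arrangements, and the one with C4–C5 and C10–C9 antiperiplanar (trans-decalin, C7 group equatorial) avoids the axial C4 and C9 substituents of the cis-fused alternative. Attack at C5 in preference to C4 is secured sterically, since C4 is fully substituted and its alkylation would create two adjacent quaternary carbons. The C8 enolate can reach C5 only through a four-membered ring, so its formation under equilibrating conditions is harmless, and both C10 epimers of 12 converge on the same enolate.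

Step 8
Reactants: 14 (4R,5R,7S,10S)-4-hydroxy-11-(triethylsilyloxy)eudesman-9-one
Product: 16 (4R,5R,7R,10R)-11-(triethylsilyloxy)eudesman-4-ol [11-O-triethylsilylcryptomeridiol; (1R,4aR,7R,8aR)-1,4a-dimethyl-7-[2-(triethylsilyloxy)propan-2-yl]decahydronaphthalen-1-ol], via N-silylhydrazone 15 (not isolated)
Conditions: TBSNHNHTBS, Sc(OTf)3 (cat.), CHCl3, 60–100 °C; then KOtBu, t-BuOH, DMSO, 23 → 60 °C
Reagents that add atoms: none
Why: Wolff–Kishner reduction in its N-silylhydrazone variant: Sc(OTf)3 catalyses condensation at the hindered C9 carbonyl without azine formation, and tert-butoxide in DMSO then frees the hydrazone anion, which loses dinitrogen well below the temperature of the classical procedure. No stereocentre is at risk because C10 is quaternary, and the mild second stage is chosen to keep the tertiary silyl ether that distinguishes the C11 from the C4 hydroxyl.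

Step 9
Reactants: 17 2-bromo-4-chloro-1-iodobenzene
Product: 19 (2-bromo-4-chlorophenyl)(2,4,6-trimethoxyphenyl)iodonium 4-methylbenzenesulfonate, via hydroxy(tosyloxy)iodoarene 18 (not isolated)
Conditions: mCPBA, TsOH·H2O, MeCN, 77 °C; then 1,3,5-trimethoxybenzene, 23 °C
Reagents that add atoms: 1,3,5-trimethoxybenzene, COc1cc(OC)cc(OC)c1; 4-methylbenzenesulfonic acid, Cc1ccc(cc1)S(=O)(=O)O
Why: One-pot oxidation of the aryl iodide to the trivalent iodine tosylate and electrophilic substitution on the electron-rich arene, the standard route to aryl(trimethoxyphenyl)iodonium salts. Aryl bromide and chloride are inert to the peracid, which is why the allyl group is not yet present.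

Step 10
Reactants: 16 (4R,5R,7R,10R)-11-(triethylsilyloxy)eudesman-4-ol; 19 (2-bromo-4-chlorophenyl)(2,4,6-trimethoxyphenyl)iodonium 4-methylbenzenesulfonate
Product: 21 (4R,5R,7R,10R)-4-(2-bromo-4-chlorophenoxy)-11-(triethylsilyloxy)eudesmane (4α-aryloxy), via sodium alkoxide 20 (not isolated)
Conditions: NaH, toluene, 0 → 23 °C; then 19, 23 → 40 °C
Reagents that add atoms: none
Why: Metal-free O-arylation of a tertiary alkoxide with a diaryliodonium salt (ligand exchange and ligand coupling at trivalent iodine), a method shown to give congested tertiary alkyl aryl ethers. The electron-rich trimethoxyphenyl ligand stays on iodine and the ortho-substituted, electron-poor bromochlorophenyl group is transferred; the C4–O bond is never broken, so the configuration set in step 7 is kept.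

Step 11
Reactants: 22 4-bromophenol
Product: 23 1-bromo-4-(prop-2-en-1-yloxy)benzene
Conditions: allyl bromide, K2CO3, acetone, 56 °C
Reagents that add atoms: 3-bromoprop-1-ene, C=CCBr
Why: Williamson ether synthesis on a phenoxide.

Step 12
Reactants: 23 1-bromo-4-(prop-2-en-1-yloxy)benzene
Product: 24 4-bromo-2-(prop-2-en-1-yl)phenol
Conditions: N,N-diethylaniline, 200 °C
Reagents that add atoms: none
Why: Aromatic Claisen rearrangement; the para position is blocked by bromine, so the [3,3] shift to the ortho carbon and tautomerisation give a single phenol.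

Step 13
Reactants: 24 4-bromo-2-(prop-2-en-1-yl)phenol
Product: 25 2-(prop-2-en-1-yl)-4-(4,4,5,5-tetramethyl-1,3,2-dioxaborolan-2-yl)phenol
Conditions: B2pin2, PdCl2(dppf) [dppf = 1,1'-bis(diphenylphosphino)ferrocene] (cat.), KOAc, 1,4-dioxane, 85 °C
Reagents that add atoms: bis(pinacolato)diboron, CC1(C)OB(OC1(C)C)B1OC(C)(C)C(C)(C)O1
Why: Miyaura borylation of an aryl bromide; the weak acetate base tolerates the free phenol and does not promote coupling of the product boronate or migration of the allyl double bond.

Step 14
Reactants: 21 (4R,5R,7R,10R)-4-(2-bromo-4-chlorophenoxy)-11-(triethylsilyloxy)eudesmane; 25 2-(prop-2-en-1-yl)-4-(4,4,5,5-tetramethyl-1,3,2-dioxaborolan-2-yl)phenol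
Product: 26 (4R,5R,7R,10R)-4-{[5-chloro-4'-hydroxy-3'-(prop-2-en-1-yl)biphenyl-2-yl]oxy}-11-(triethylsilyloxy)eudesmane
Conditions: PdCl2(dppf) (cat.), K2CO3, 1,4-dioxane–H2O, 85 °C
Reagents that add atoms: none
Why: Suzuki–Miyaura coupling; with this bisphosphine-ligated catalyst, oxidative addition into the C–Br bond is much faster than into the C–Cl bond, so the biaryl bond forms ortho to the ether oxygen and the chloride is kept for step 15.

Step 15
Reactants: 26 (4R,5R,7R,10R)-4-{[5-chloro-4'-hydroxy-3'-(prop-2-en-1-yl)biphenyl-2-yl]oxy}-11-(triethylsilyloxy)eudesmane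
Product: 27 (4R,5R,7R,10R)-4-{[4'-hydroxy-3',5-di(prop-2-en-1-yl)biphenyl-2-yl]oxy}-11-(triethylsilyloxy)eudesmane
Conditions: allylB(pin), Pd(OAc)2 (cat.), 2-dicyclohexylphosphino-2',4',6'-triisopropylbiphenyl (cat.), K3PO4, THF–H2O, 60 °C
Reagents that add atoms: 2-(prop-2-en-1-yl)-4,4,5,5-tetramethyl-1,3,2-dioxaborolane, C=CCB1OC(C)(C)C(C)(C)O1
Why: Suzuki–Miyaura allylation of an aryl chloride with a dialkylbiarylphosphine-ligated palladium catalyst, which activates electron-rich aryl chlorides. The unsubstituted allyl group raises no regiochemical question, and the mild base and temperature are chosen to limit migration of the double bonds into conjugation.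

Step 16
Reactants: 27 (4R,5R,7R,10R)-4-{[4'-hydroxy-3',5-di(prop-2-en-1-yl)biphenyl-2-yl]oxy}-11-(triethylsilyloxy)eudesmane
Product: 28 2-(prop-2-en-1-yl)-4-{5-(prop-2-en-1-yl)-2-[((1R,4aR,7R,8aR)-7-(2-hydroxypropan-2-yl)-1,4a-dimethyldecahydronaphthalen-1-yl)oxy]phenyl}phenol (CNP0219722.1)
Conditions: Bu4NF, THF, 23 °C
Reagents that add atoms: none
Why: Fluoride-induced cleavage of the triethylsilyl ether; the non-acidic conditions spare the tertiary alkyl aryl ether, which would ionise under acid, and leave the allyl groups in place.

## Compound list

1 | 2-methylbut-3-yn-2-ol | CC(C)(O)C#C | starting material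
2 | triethyl[(2-methylbut-3-yn-2-yl)oxy]silane | CC[Si](CC)(CC)OC(C)(C)C#C | intermediate
3 | chlorobis(cyclopentadienyl)[(1E)-3-methyl-3-(triethylsilyloxy)but-1-en-1-yl]zirconium (not isolated) | CC[Si](CC)(CC)OC(C)(C)/C=C/[Zr](Cl)(C1C=CC=C1)C1C=CC=C1 | intermediate
4 | triethyl{[(3E)-4-iodo-2-methylbut-3-en-2-yl]oxy}silane | CC[Si](CC)(CC)OC(C)(C)/C=C/I | intermediate
5 | 2,6-dimethylcyclohexan-1-one (cis/trans mixture) | CC1CCCC(C)C1=O | starting material
6 | (2S)-2-ethenyl-2,6-dimethylcyclohexan-1-one (both C6 epimers) | C=C[C@]1(C)CCCC(C)C1=O | intermediate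
7 | [(1E)-3-methyl-3-(triethylsilyloxy)but-1-en-1-yl]lithium (not isolated) | [Li]/C=C/C(C)(C)O[Si](CC)(CC)CC | intermediate
8 | (2S)-2-ethenyl-2,6-dimethyl-1-[(1E)-3-methyl-3-(triethylsilyloxy)but-1-en-1-yl]cyclohexan-1-ol (mixture at C1 and C6) | C=C[C@]1(C)CCCC(C)C1(O)/C=C/C(C)(C)O[Si](CC)(CC)CC | intermediate
9 | potassium alkoxide of 8 (not isolated) | C=C[C@]1(C)CCCC(C)C1([O-])/C=C/C(C)(C)O[Si](CC)(CC)CC.[K+] | intermediate
10 | potassium (6E,9S)-2,6-dimethyl-9-[2-(triethylsilyloxy)propan-2-yl]cyclodeca-1(10),6-dien-1-olate (not isolated) | C/C1=C\C[C@H](C(C)(C)O[Si](CC)(CC)CC)C=C([O-])C(C)CCC1.[K+] | intermediate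
11 | (6E,9S)-2,6-dimethyl-9-[2-(triethylsilyloxy)propan-2-yl]cyclodec-6-en-1-one (both C2 epimers) | C/C1=C\C[C@H](C(C)(C)O[Si](CC)(CC)CC)CC(=O)C(C)CCC1 | intermediate
12 | (6R,7R,9S)-6,7-epoxy-2,6-dimethyl-9-[2-(triethylsilyloxy)propan-2-yl]cyclodecan-1-one (trans epoxide; both C2 epimers) | C[C@@]12CCCC(C)C(=O)C[C@@H](C(C)(C)O[Si](CC)(CC)CC)C[C@H]1O2 | intermediate
13 | potassium (1Z,6R,7R,9S)-6,7-epoxy-2,6-dimethyl-9-[2-(triethylsilyloxy)propan-2-yl]cyclodec-1-en-1-olate (ring carbons trans across the enolate double bond; not isolated) | C[C@@]12CCC/C(C)=C(\[O-])C[C@@H](C(C)(C)O[Si](CC)(CC)CC)C[C@H]1O2.[K+] | intermediate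
14 | (4R,5R,7S,10S)-4-hydroxy-11-(triethylsilyloxy)eudesman-9-one (4α-OH, 5α-H, 10β-CH3, trans-fused) | O[C@]1(C)CCC[C@]2(C)C(=O)C[C@@H](C(C)(C)O[Si](CC)(CC)CC)C[C@H]21 | intermediate
15 | N-(tert-butyldimethylsilyl)hydrazone of 14 (not isolated) | O[C@]1(C)CCC[C@]2(C)C(=NN[Si](C)(C)C(C)(C)C)C[C@@H](C(C)(C)O[Si](CC)(CC)CC)C[C@H]21 | intermediate
16 | (4R,5R,7R,10R)-11-(triethylsilyloxy)eudesman-4-ol (11-O-triethylsilylcryptomeridiol) | O[C@]1(C)CCC[C@]2(C)CC[C@@H](C(C)(C)O[Si](CC)(CC)CC)C[C@H]21 | intermediate
17 | 2-bromo-4-chloro-1-iodobenzene | Clc1ccc(I)c(Br)c1 | starting material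
18 | 2-bromo-4-chloro-1-[hydroxy(tosyloxy)-λ3-iodanyl]benzene (not isolated) | Cc1ccc(cc1)S(=O)(=O)OI(O)c1ccc(Cl)cc1Br | intermediate
19 | (2-bromo-4-chlorophenyl)(2,4,6-trimethoxyphenyl)iodonium 4-methylbenzenesulfonate | COc1cc(OC)c([I+]c2ccc(Cl)cc2Br)c(OC)c1.Cc1ccc(cc1)S(=O)(=O)[O-] | intermediate
20 | sodium alkoxide of 16 (not isolated) | [O-][C@]1(C)CCC[C@]2(C)CC[C@@H](C(C)(C)O[Si](CC)(CC)CC)C[C@H]21.[Na+] | intermediate
21 | (4R,5R,7R,10R)-4-(2-bromo-4-chlorophenoxy)-11-(triethylsilyloxy)eudesmane | Clc1ccc(O[C@]2(C)CCC[C@]3(C)CC[C@@H](C(C)(C)O[Si](CC)(CC)CC)C[C@H]32)c(Br)c1 | intermediate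
22 | 4-bromophenol | Oc1ccc(Br)cc1 | starting material
23 | 1-bromo-4-(prop-2-en-1-yloxy)benzene | C=CCOc1ccc(Br)cc1 | intermediate
24 | 4-bromo-2-(prop-2-en-1-yl)phenol | C=CCc1cc(Br)ccc1O | intermediate
25 | 2-(prop-2-en-1-yl)-4-(4,4,5,5-tetramethyl-1,3,2-dioxaborolan-2-yl)phenol | C=CCc1cc(ccc1O)B1OC(C)(C)C(C)(C)O1 | intermediate
26 | (4R,5R,7R,10R)-4-{[5-chloro-4'-hydroxy-3'-(prop-2-en-1-yl)biphenyl-2-yl]oxy}-11-(triethylsilyloxy)eudesmane | Clc1ccc(O[C@]2(C)CCC[C@]3(C)CC[C@@H](C(C)(C)O[Si](CC)(CC)CC)C[C@H]32)c(-c2ccc(O)c(CC=C)c2)c1 | intermediate
27 | (4R,5R,7R,10R)-4-{[4'-hydroxy-3',5-di(prop-2-en-1-yl)biphenyl-2-yl]oxy}-11-(triethylsilyloxy)eudesmane | C=CCc1ccc(O[C@]2(C)CCC[C@]3(C)CC[C@@H](C(C)(C)O[Si](CC)(CC)CC)C[C@H]32)c(-c2ccc(O)c(CC=C)c2)c1 | intermediate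
28 | 2-(prop-2-en-1-yl)-4-{5-(prop-2-en-1-yl)-2-[((1R,4aR,7R,8aR)-7-(2-hydroxypropan-2-yl)-1,4a-dimethyldecahydronaphthalen-1-yl)oxy]phenyl}phenol (CNP0219722.1) | C=CCc1ccc(O[C@]2(C)CCC[C@]3(C)CC[C@@H](C(C)(C)O)C[C@H]32)c(-c2ccc(O)c(CC=C)c2)c1 | target

## Step count and least certain steps

Total steps: 16. Longest linear sequence: 11 (steps 1, 2, 4, 5, 6, 7, 8, 10, 14, 15, 16).

**Step 7 (key step).** The most likely failure is closure through the folded chair–chair arrangement, which would give the cis-fused C10 epimer, or alkylation on the enolate oxygen. Neither the enolate geometry nor the ring conformation is locked, and the margin in favour of the trans-decalin transition state rests on conformational analysis only. The fallback reverses the polarity of the closure; it sets out from 11 and returns at 16. 11 is converted under equilibrating conditions (KHMDS with a slight excess of ketone, then PhNTf2) into the more substituted enol triflate, (6E,9S)-2,6-dimethyl-9-[2-(triethylsilyloxy)propan-2-yl]cyclodeca-1,6-dien-1-yl trifluoromethanesulfonate F1. F1 is reduced (Pd(OAc)2, PPh3, HCO2H, Bu3N) to (4E)-11-(triethylsilyloxy)germacra-4,9-diene F2. Aqueous formic acid then protonates C9, the C4=C5 alkene attacks the C10 cation through C5, and water captures the C4 cation from the face away from the C10 methyl, as in the acid cyclisation of germacradienols to eudesmane-4,11-diols. This should give cryptomeridiol F3 with loss of the silyl group. Silylation of the less hindered C11 hydroxyl (TESOTf, 2,6-lutidine, −78 °C) returns 16, and step 8 is no longer needed.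

**Step 3.** The most likely failure is insufficient facial discrimination in the bond-forming reductive elimination, or a second vinylation at C6, because the ketone is substituted on both α-carbons and carries no blocking group. The fallback uses an auxiliary; it sets out from 5 and returns at 6. 5 is condensed with (R)-1-phenylethanamine to (R)-N-(2,6-dimethylcyclohexylidene)-1-phenylethanamine F4. Its enamine tautomer adds to methyl acrylate in the deracemising Michael reaction of chiral imines, and aqueous acetic acid liberates methyl 3-[(1S)-1,3-dimethyl-2-oxocyclohexyl]propanoate F5. Saponification (LiOH) gives 3-[(1S)-1,3-dimethyl-2-oxocyclohexyl]propanoic acid F6, and Kochi oxidative decarboxylation (Pb(OAc)4, Cu(OAc)2, pyridine, benzene, 80 °C) turns the propanoic acid chain into the vinyl group of 6.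

**Step 6.** The most likely failure is oxygen delivery to the other alkene face, should the ring prefer the other planar-chiral conformer and override the catalyst. The fallback inverts the facial sense; it sets out from 11 and returns at 12. NBS in aqueous THF adds bromine to the face that the oxidant prefers and water to C4 from the opposite side, giving (6R,7S,9R)-7-bromo-6-hydroxy-2,6-dimethyl-9-[2-(triethylsilyloxy)propan-2-yl]cyclodecan-1-one F7. K2CO3 in methanol then closes the C4 oxygen onto C5 with inversion, which places the epoxide oxygen on the face required for 12.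

**Step 10.** The most likely failure is base-induced aryne formation from the iodonium salt, which would scramble the substitution pattern, or sluggish ligand coupling, because the alkoxide is tertiary and shielded by the axial C4 methyl and the C6 methylene. The fallback sets out from 16 and 17 and returns at 21. The sodium alkoxide of 16 is coupled at the C–I bond of 17 by zerovalent palladium with a bulky dialkylbiarylphosphine (Pd2(dba)3, 2-(di-tert-butylphosphino)biphenyl, toluene, 80 °C), the conditions known for aryl tert-alkyl ethers. It makes no new compound.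

**Step 8.** The most likely failure is incomplete hydrazone formation at the neopentyl C9 carbonyl, or loss of the triethylsilyl group if the basic stage has to be heated for long. The fallback is a radical deoxygenation; it sets out from 14 and returns at 16. NaBH4 reduces 14 to (4R,5R,7S,10S)-11-(triethylsilyloxy)eudesmane-4,9-diol F8 (either C9 epimer). NaH, CS2 and MeI convert the secondary hydroxyl, in preference to the tertiary one, into O-[(4R,5R,7S,10S)-4-hydroxy-11-(triethylsilyloxy)eudesman-9-yl] S-methyl carbonodithioate F9. Bu3SnH with AIBN in toluene at 110 °C (Barton–McCombie) then gives 16.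

## Further compounds

F1 | step 7 | (6E,9S)-2,6-dimethyl-9-[2-(triethylsilyloxy)propan-2-yl]cyclodeca-1,6-dien-1-yl trifluoromethanesulfonate | C/C1=C\C[C@H](C(C)(C)O[Si](CC)(CC)CC)CC(OS(=O)(=O)C(F)(F)F)=C(C)CCC1
F2 | step 7 | (4E)-11-(triethylsilyloxy)germacra-4,9-diene (side-chain carbon as in 11) | C/C1=C\C[C@H](C(C)(C)O[Si](CC)(CC)CC)CC=C(C)CCC1
F3 | step 7 | cryptomeridiol, (4R,5R,7R,10R)-eudesmane-4,11-diol | O[C@]1(C)CCC[C@]2(C)CC[C@@H](C(C)(C)O)C[C@H]21
F4 | step 3 | (R)-N-(2,6-dimethylcyclohexylidene)-1-phenylethanamine | CC1CCCC(C)C1=N[C@H](C)c1ccccc1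
F5 | step 3 | methyl 3-[(1S)-1,3-dimethyl-2-oxocyclohexyl]propanoate | COC(=O)CC[C@]1(C)CCCC(C)C1=O
F6 | step 3 | 3-[(1S)-1,3-dimethyl-2-oxocyclohexyl]propanoic acid | OC(=O)CC[C@]1(C)CCCC(C)C1=O
F7 | step 6 | (6R,7S,9R)-7-bromo-6-hydroxy-2,6-dimethyl-9-[2-(triethylsilyloxy)propan-2-yl]cyclodecan-1-one | C[C@@]1(O)CCCC(C)C(=O)C[C@@H](C(C)(C)O[Si](CC)(CC)CC)C[C@@H]1Br
F0 | step 10 | none | none
F8 | step 8 | (4R,5R,7S,10S)-11-(triethylsilyloxy)eudesmane-4,9-diol | O[C@]1(C)CCC[C@]2(C)C(O)C[C@@H](C(C)(C)O[Si](CC)(CC)CC)C[C@H]21
F9 | step 8 | O-[(4R,5R,7S,10S)-4-hydroxy-11-(triethylsilyloxy)eudesman-9-yl] S-methyl carbonodithioate | O[C@]1(C)CCC[C@]2(C)C(OC(=S)SC)C[C@@H](C(C)(C)O[Si](CC)(CC)CC)C[C@H]21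
A1 | alternative 1 | 1-acetyl-2-methyl-2-(2-oxopropyl)-5-(2-hydroxypropan-2-yl)cyclohexane, acetyl cis to oxopropyl | CC(=O)C[C@]1(C)CC[C@@H](C(C)(C)O)C[C@@H]1C(C)=O
A2 | alternative 1 | (R)-α-terpineol | CC1=CC[C@H](C(C)(C)O)CC1
A3 | alternative 1 | pentane-2,4-dione | CC(=O)CC(C)=O
A4 | alternative 1 | 4α,11-dihydroxyeudesman-2-one | O[C@]1(C)CC(=O)C[C@]2(C)CC[C@@H](C(C)(C)O)C[C@H]21
A5 | alternative 2 | methyl 3-(3-allyl-4-tert-butyldimethylsilyloxyphenyl)-4-[11-(triethylsilyloxy)eudesman-4α-yloxy]benzoate | COC(=O)c1ccc(O[C@]2(C)CCC[C@]3(C)CC[C@@H](C(C)(C)O[Si](CC)(CC)CC)C[C@H]32)c(-c2ccc(O[Si](C)(C)C(C)(C)C)c(CC=C)c2)c1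
A6 | alternative 2 | 4α-{[(3-allyl-4-tert-butyldimethylsilyloxyphenyl)ethynyl]oxy}-11-(triethylsilyloxy)eudesmane | C=CCc1cc(C#CO[C@]2(C)CCC[C@]3(C)CC[C@@H](C(C)(C)O[Si](CC)(CC)CC)C[C@H]32)ccc1O[Si](C)(C)C(C)(C)C
A7 | alternative 2 | methyl coumalate (methyl 2-oxo-2H-pyran-5-carboxylate) | COC(=O)C1=COC(=O)C=C1
A8 | alternative 3 | 11-(triethylsilyloxy)eudesm-1-en-4α-ol | O[C@]1(C)CC=C[C@]2(C)CC[C@@H](C(C)(C)O[Si](CC)(CC)CC)C[C@H]21
A9 | alternative 3 | 11-O-triethylsilylelemol | C=C[C@]1(C)CC[C@@H](C(C)(C)O[Si](CC)(CC)CC)C[C@H]1C(C)=C
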